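Assumption: flavone numbering (O1, C2, C3, C4, C4a, C5 to C8, C8a; rings A, C and B) is used for the target and for ring A of every intermediate, and compounds 1, 3, 5 and 16 are taken to be purchasable.

## Analysis of the target

Compound 27 is a flavonol: a 4H-chromen-4-one (benzo ring A fused to pyranone ring C) with a 4-hydroxyphenyl ring B on C2, hydroxyls on C3, C5 and C7, and a 2-methylbut-3-en-2-yl (1,1-dimethylallyl) group on C8. It has no stereocentre and no stereogenic double bond, so the problem is one of regiochemistry and chemoselectivity only. The sensitive parts are the terminal alkene and the electron-rich tetraphenol. The alkene lies next to O7 and can close onto O7–H to a dihydrofuran under acid or with halonium and epoxidising reagents; the tetraphenol is oxidised by air in base. The hard part is ring A: C8 carries a quaternary carbon and sits between the oxygenated carbons C7 and C8a. Direct C-alkylation of a phloroglucinol gives the linear prenyl isomer, does not distinguish C6 from C8, and leaves O5, O7 and O8a undifferentiated, although only O8a may close ring C. The strategy rests on the atom row C7(O)–C8(CMe2CH=CH2)–C8a(O). The fragment O–C7–C8–CMe2 is the pattern of a siloxyalkyne, and C8a, C4a, C5 and C6 are the four ring carbons of a 3-oxygenated cyclobutenone. Building ring A from these two pieces puts the quaternary carbon in place before the ring exists and leaves O8a as the only free oxygen.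

## Retrosynthetic reasoning

27 to 26. The last operation should only break Si–O bonds. All three phenols are carried as triisopropylsilyl ethers, so one buffered fluoride treatment unmasks them and no acid comes near the alkene beside O7.

26 to 23. The C3–O bond is cut. C3–H of flavone 23 is the one vinylic proton next to the carbonyl and can be lithiated, borylated and oxidised. An electrophilic oxidant is avoided because the terminal alkene would compete. This puts the C3 oxygen on late, so no protecting group for it is needed.

23 to 21. The O1–C2 bond is cut. The forward step is a 6-endo closure of the free O8a phenol onto ynone 21. It is run through the amine adduct 22, so that 5-exo closure to an aurone is avoided. Only O8a is free, so ring C cannot close to the 6-substituted isomer.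

21 to 15 and 18. The C3–C4 bond is cut, via alcohol 20. The three-carbon bridge comes from an aldehyde carbon on ring A and the acetylide 19, which is made in the flask from dibromoalkene 18. Compound 18 is two steps from 16, with 3 supplying the silyl group. The alkyne brings C2, C3 and ring B in one piece at the oxidation level of the flavone after one alcohol oxidation.

15 to 14. The C4a–C4 bond is cut. In phenol 14 the only free position ortho to the free hydroxyl is C4a, so a magnesium-directed ortho-formylation has one site to choose. The para position C6 is not reached by a phenoxide-bound electrophile.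

14 to 4 and 9. This is the central disconnection. The C8a–C8 and C7–C6 bonds are cut (the C4a–C8a bond of the cyclobutenone is broken and re-formed in the cascade). Ring A is taken apart into cyclobutenone 4 (C8a, C4a, C5 with its oxygen, C6) and siloxyalkyne 9 (C8 with the quaternary group, C7 with its oxygen). The cut is made here because it is the only one that places the quaternary carbon on an sp carbon, where crowding costs little. It also delivers O8a free with O5 and O7 protected, which is the differentiation the later ring closure needs.

4 to 2 and 1. Cyclobutenone 4 is the O-silyl derivative of dione 2 (silyl group from 3). Dione 2 is the hydrolysis product of the commercial vinylogous ester 1.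

9 to 6 and 5. The alkyne carbon that becomes C8 is inserted between the quaternary carbon and the carboxyl carbon of ester 6 by a carbenoid rearrangement through 7 and 8. The resulting ynolate is silylated on oxygen with 3. Ester 6 comes from acid 5, which already contains the complete 1,1-dimethylallyl unit.

## Alternatives that were turned down

Alternative 1: Ring A is opened at C4a–C8a to a cinnamoyl triketo ester, stored as the 4-hydroxy-2-pyrone A2. In the forward step a magnesium alkoxide opens the lactone of A2. The chelated tricarbonyl chain then undergoes an intramolecular Claisen condensation (C4a carbanion onto the C8a ester carbonyl) to give chalcone A1.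
- For: it is biomimetic and forms ring A with the whole C6–C3–C6 skeleton in one step. It needs no silyl groups on ring A. On this point it is stronger than the chosen route, which needs four more steps after ring A to reach the flavone skeleton.
- Against: the electrophilic ester carbonyl C8a is next to C8, which already bears the tertiary alkyl group, so the ring-closing attack is neopentyl-like. Relactonisation and aldol-type closures compete, and the enone is a Michael acceptor for alkoxide.
- Against: A1 has three free phenols, and O5 and O8a both flank the acyl group. Ring C can therefore close on either, leading to the 6- and the 8-substituted series, and oxidative closure of chalcones with a second ortho hydroxyl tends towards aurones.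
- Against: A2 still needs a tertiary alkyl group on C3 of a pyrone, so the hard bond is only moved.
- The chosen route gives in exchange a quaternary carbon attached at an sp carbon and a ring A in which only O8a is free.

Alternative 2: Ring C is cut at C3–C4, which leads back to dialdehyde A4. In the forward step a thiazolium-derived carbene with an amine base forms the Breslow intermediate at the aromatic aldehyde of A4. It adds to the aliphatic aldehyde to give the 3-hydroxychroman-4-one A3 as a diastereomer mixture.
- For: the C4 ketone and the C3 hydroxyl are made together under mild catalytic conditions. The chosen route needs a separate lithiation–borylation–oxidation for the C3 oxygen, so the alternative is stronger here.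
- Against: it does not touch the real difficulty. Ring A with the C8 quaternary group and differentiated oxygens has to exist before A4 can be made.
- Against: A4 requires O-alkylation of O8a, the most hindered phenol, by a secondary benzylic electrophile, and it is an easily enolised α-aryl-α-aryloxy aldehyde.
- Against: A3 is one oxidation level below the flavonol, and its acetal protecting groups need acid for removal, which endangers the alkene beside O7.
- The chosen route solves ring A in its key step and ends with a fluoride deprotection.

Alternative 3: The C5–O and C4a–C4 bonds are cut. In the forward step fluoride converts silyl triflate A6 into the C4a–C5 aryne. The carboxylate of acid A7 adds at C5 and the aryl anion at C4a takes over the acyl group, giving ketone A5.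
- For: the orientation of addition is well controlled by the inductive effect of the C8a oxygen. The C3 oxygen arrives inside the acyl group. On these two points it matches or exceeds the chosen route.
- Against: A6 is a pentasubstituted benzene that already holds the quaternary carbon between two oxygens together with adjacent silyl and triflate groups, so the main problem is moved into a long precursor synthesis.
- Against: the hydroxyl set free in A5 is O5, not O8a. Ring C closure would need selective unmasking of O8a beside the O7 acetal while O5 competes, and acid would again be needed.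
- Against: C2 and ring B still have to be added and ring C closed oxidatively.
- The chosen route is shorter from ring A onwards and frees exactly the oxygen that must close ring C.

Key step: step 5

## Route

Step 1
Reactants: 1 3-ethoxycyclobut-2-en-1-one
Product: 2 cyclobutane-1,3-dione
Conditions: 1 M aq. HCl, THF, 0 °C to rt; evaporate, triturate
Reagents that add atoms: water, O
Why: Acid-catalysed hydrolysis of a vinylogous ester: water adds to C3 of the protonated enone and ethanol leaves (addition–elimination). The dione is a strong carbon acid and is used freshly made.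

Step 2
Reactants: 2 cyclobutane-1,3-dione; 3 chlorotriisopropylsilane
Product: 4 3-(triisopropylsilyloxy)cyclobut-2-en-1-one
Conditions: Et3N, CH2Cl2, 0 °C to rt; filter under argon, short-path distillation
Reagents that add atoms: none
Why: O-Silylation of a vinylogous acid: the triethylammonium enolate attacks silicon through oxygen, as in silyl ester formation. The bulky silyl group should make the vinylogous silyl ester stable enough to handle under dry conditions.

Step 3
Reactants: 5 2,2-dimethylbut-3-enoic acid
Product: 6 ethyl 2,2-dimethylbut-3-enoate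
Conditions: EtI, K2CO3, DMF, rt
Reagents that add atoms: iodoethane, CCI
Why: Carboxylate O-alkylation by SN2 displacement on iodoethane. No acid is used, so the allylic quaternary centre and the alkene are untouched.

Step 4
Reactants: 6 ethyl 2,2-dimethylbut-3-enoate; 3 chlorotriisopropylsilane
Product: 9 [(3,3-dimethylpent-4-en-1-yn-1-yl)oxy]triisopropylsilane, via lithium dibromoenolate 7 (not isolated), via lithium ynolate 8 (not isolated)
Conditions: CH2Br2, lithium 2,2,6,6-tetramethylpiperidide, THF, −78 °C; 6; LiN(SiMe3)2, then n-BuLi, −78 °C to rt; 3, −78 to 0 °C; aqueous work-up, distillation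
Reagents that add atoms: dibromomethane, BrCBr
Why: Kowalski ester homologation stopped at the ynolate: LiCHBr2 adds to the ester and the adduct collapses to dibromoenolate 7, bromine–lithium exchange gives a carbenoid, and the tertiary alkyl group migrates to the carbenoid carbon with loss of LiBr to give ynolate 8. The bulky chlorosilane 3 should silylate the ynolate on oxygen and not on carbon.

Step 5
Reactants: 4 3-(triisopropylsilyloxy)cyclobut-2-en-1-one; 9 [(3,3-dimethylpent-4-en-1-yn-1-yl)oxy]triisopropylsilane
Product: 14 2-(2-methylbut-3-en-2-yl)-3,5-bis(triisopropylsilyloxy)phenol, via siloxy vinylketene 10 (not isolated), via 4-vinylcyclobutenone 11 (not isolated), via dienylketene 12 (not isolated), via cyclohexa-2,4-dienone 13 (not isolated)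
Conditions: toluene, 110 °C, sealed tube, argon, 9 (1.5 equiv)
Reagents that add atoms: none
Why: This is a Danheiser benzannulation of a cyclobutenone with a siloxyalkyne, a known pericyclic cascade. Heat opens 4 by four-electron electrocyclic ring opening to vinylketene 10. The ketene carbon (future C8a) bonds to the alkyne carbon that bears the quaternary group (future C8) and the ketene α-carbon (future C6) bonds to the siloxy carbon (future C7) in a [2+2] cycloaddition that gives 11. A second four-electron opening gives dienylketene 12, which closes the six-membered ring A by six-electron electrocyclisation (C4a to C8a) to dienone 13, and tautomerisation gives the phenol. The only stereocentre formed, C4 of 11, is lost on ring opening, so no stereocontrol is needed. The selectivity needed is the orientation of the [2+2] step; the polarisation of the siloxyalkyne secures it, because the carbon β to oxygen is the nucleophile and the ketene carbonyl carbon the electrophile, which places the quaternary substituent between the new phenol and the siloxy carbon. The quaternary carbon is bonded beforehand to an sp carbon, so no substitution at a crowded aromatic position is required, and the oxygens emerge differentiated with O8a free and O5 and O7 silylated. The excess of 9 should limit acylation of the product phenol by 10.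

Step 6
Reactants: 14 2-(2-methylbut-3-en-2-yl)-3,5-bis(triisopropylsilyloxy)phenol
Product: 15 2-hydroxy-3-(2-methylbut-3-en-2-yl)-4,6-bis(triisopropylsilyloxy)benzaldehyde
Conditions: MgCl2, Et3N, (CH2O)n, MeCN, reflux; cold 5% aq. citric acid work-up
Reagents that add atoms: paraformaldehyde (as formaldehyde), C=O
Why: Magnesium-mediated ortho-formylation (Casnati–Skattebøl): the magnesium phenoxide delivers formaldehyde to the ortho carbon through a chelate, and a second formaldehyde oxidises the benzylic alkoxide to the aldehyde. C4a is the only free ortho position, and the para position C6 is not reached from the chelate.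

Step 7
Reactants: 16 4-hydroxybenzaldehyde; 3 chlorotriisopropylsilane
Product: 17 4-(triisopropylsilyloxy)benzaldehyde
Conditions: imidazole, DMF, rt
Reagents that add atoms: none
Why: Standard imidazole-promoted silylation of a phenol. The silyl group matches those on ring A, so one fluoride treatment removes all of them at the end.

Step 8
Reactants: 17 4-(triisopropylsilyloxy)benzaldehyde
Product: 18 [4-(2,2-dibromoethenyl)phenoxy]triisopropylsilane
Conditions: CBr4, PPh3, CH2Cl2, 0 °C
Reagents that add atoms: tetrabromomethane, BrC(Br)(Br)Br
Why: First stage of the Corey–Fuchs reaction: Wittig olefination of the aldehyde by Ph3P=CBr2, formed in the flask from CBr4 and PPh3.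

Step 9
Reactants: 18 [4-(2,2-dibromoethenyl)phenoxy]triisopropylsilane; 15 2-hydroxy-3-(2-methylbut-3-en-2-yl)-4,6-bis(triisopropylsilyloxy)benzaldehyde
Product: 20 2-{1-hydroxy-3-[4-(triisopropylsilyloxy)phenyl]prop-2-yn-1-yl}-6-(2-methylbut-3-en-2-yl)-3,5-bis(triisopropylsilyloxy)phenol (racemic), via lithium acetylide 19 (not isolated)
Conditions: 18 (2.5 equiv), n-BuLi (2 equiv per 18), THF, −78 °C; then 15, −78 to 0 °C; H2O; crude product used at once
Reagents that add atoms: none
Why: Second stage of the Corey–Fuchs reaction taken to the lithium acetylide 19 (bromine–lithium exchange, loss of LiBr, deprotonation), which adds 1,2 to the aldehyde. One equivalent of 19 is spent on the phenol and returns as the terminal alkyne. The carbinol centre forms racemic and is removed in step 10.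

Step 10
Reactants: 20 2-{1-hydroxy-3-[4-(triisopropylsilyloxy)phenyl]prop-2-yn-1-yl}-6-(2-methylbut-3-en-2-yl)-3,5-bis(triisopropylsilyloxy)phenol (racemic)
Product: 21 1-[2-hydroxy-3-(2-methylbut-3-en-2-yl)-4,6-bis(triisopropylsilyloxy)phenyl]-3-[4-(triisopropylsilyloxy)phenyl]prop-2-yn-1-one
Conditions: MnO2 (activated, excess), CH2Cl2, rt
Reagents that add atoms: none
Why: MnO2 oxidation of a doubly activated (benzylic and propargylic) alcohol. The phenol, the silyl ethers and the isolated alkene should be left alone, and the stereocentre disappears.

Step 11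
Reactants: 21 1-[2-hydroxy-3-(2-methylbut-3-en-2-yl)-4,6-bis(triisopropylsilyloxy)phenyl]-3-[4-(triisopropylsilyloxy)phenyl]prop-2-yn-1-one
Product: 23 8-(2-methylbut-3-en-2-yl)-5,7-bis(triisopropylsilyloxy)-2-[4-(triisopropylsilyloxy)phenyl]-4H-chromen-4-one, via enaminone 22 (not isolated)
Conditions: Et2NH, EtOH, rt to 50 °C
Reagents that add atoms: none
Why: Amine-mediated 6-endo ring closure: diethylamine adds to the ynone to give β-enaminone 22, then the O8a phenol attacks the β-carbon and the amine is expelled (addition–elimination). This path gives the chromen-4-one and avoids the 5-exo closure to an aurone that plain base can cause; the enaminone geometry does not matter.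

Step 12
Reactants: 23 8-(2-methylbut-3-en-2-yl)-5,7-bis(triisopropylsilyloxy)-2-[4-(triisopropylsilyloxy)phenyl]-4H-chromen-4-one
Product: 26 3-hydroxy-8-(2-methylbut-3-en-2-yl)-5,7-bis(triisopropylsilyloxy)-2-[4-(triisopropylsilyloxy)phenyl]-4H-chromen-4-one, via 3-lithioflavone 24 (not isolated), via dimethyl boronate 25 (not isolated)
Conditions: LiN(i-Pr)2, THF, −78 °C; B(OMe)3, −78 to 0 °C; AcOH, 30% aq. H2O2, 0 °C to rt
Reagents that add atoms: hydrogen peroxide, OO
Why: Lithiation of the flavone at C3 (the vinylic C–H next to the carbonyl), trapping on boron, and oxidative 1,2-shift of C3 from boron to oxygen. The unactivated terminal alkene should not react with the amide base or with buffered peroxide.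

Step 13
Reactants: 26 3-hydroxy-8-(2-methylbut-3-en-2-yl)-5,7-bis(triisopropylsilyloxy)-2-[4-(triisopropylsilyloxy)phenyl]-4H-chromen-4-one
Product: 27 3,5,7-trihydroxy-2-(4-hydroxyphenyl)-8-(2-methylbut-3-en-2-yl)-4H-chromen-4-one
Conditions: Bu4NF, AcOH, THF, 0 °C, argon; pH 5 buffer work-up
Reagents that add atoms: none
Why: Fluoride cleaves aryl silyl ethers quickly because phenoxide is a good leaving group on silicon. Acetic acid buffering should protect the tetraphenol from air oxidation in base, and no acid strong enough to cyclise O7 onto the alkene is present.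

## Compound list

1 | 3-ethoxycyclobut-2-en-1-one | CCOC1=CC(=O)C1 | starting material
2 | cyclobutane-1,3-dione | O=C1CC(=O)C1 | intermediate
3 | chlorotriisopropylsilane | CC(C)[Si](Cl)(C(C)C)C(C)C | starting material
4 | 3-(triisopropylsilyloxy)cyclobut-2-en-1-one | CC(C)[Si](OC1=CC(=O)C1)(C(C)C)C(C)C | intermediate
5 | 2,2-dimethylbut-3-enoic acid | C=CC(C)(C)C(=O)O | starting material
6 | ethyl 2,2-dimethylbut-3-enoate | C=CC(C)(C)C(=O)OCC | intermediate
7 | lithium 1,1-dibromo-3,3-dimethylpenta-1,4-dien-2-olate (not isolated) | C=CC(C)(C)C([O-])=C(Br)Br.[Li+] | intermediate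
8 | lithium 3,3-dimethylpent-4-en-1-yn-1-olate (not isolated) | C=CC(C)(C)C#C[O-].[Li+] | intermediate
9 | [(3,3-dimethylpent-4-en-1-yn-1-yl)oxy]triisopropylsilane | C=CC(C)(C)C#CO[Si](C(C)C)(C(C)C)C(C)C | intermediate
10 | 3-(triisopropylsilyloxy)buta-1,3-dien-1-one (not isolated) | C=C(O[Si](C(C)C)(C(C)C)C(C)C)C=C=O | intermediate
11 | 2-(2-methylbut-3-en-2-yl)-3-(triisopropylsilyloxy)-4-[1-(triisopropylsilyloxy)ethenyl]cyclobut-2-en-1-one (racemic, not isolated) | C=CC(C)(C)C1=C(O[Si](C(C)C)(C(C)C)C(C)C)C(C(=C)O[Si](C(C)C)(C(C)C)C(C)C)C1=O | intermediate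
12 | (3E)-2-(2-methylbut-3-en-2-yl)-3,5-bis(triisopropylsilyloxy)hexa-1,3,5-trien-1-one (not isolated) | O=C=C(C(C)(C)C=C)/C(O[Si](C(C)C)(C(C)C)C(C)C)=C\C(=C)O[Si](C(C)C)(C(C)C)C(C)C | intermediate
13 | 2-(2-methylbut-3-en-2-yl)-3,5-bis(triisopropylsilyloxy)cyclohexa-2,4-dien-1-one (not isolated) | C=CC(C)(C)C1=C(O[Si](C(C)C)(C(C)C)C(C)C)C=C(O[Si](C(C)C)(C(C)C)C(C)C)CC1=O | intermediate
14 | 2-(2-methylbut-3-en-2-yl)-3,5-bis(triisopropylsilyloxy)phenol | C=CC(C)(C)c1c(O)cc(O[Si](C(C)C)(C(C)C)C(C)C)cc1O[Si](C(C)C)(C(C)C)C(C)C | intermediate
15 | 2-hydroxy-3-(2-methylbut-3-en-2-yl)-4,6-bis(triisopropylsilyloxy)benzaldehyde | C=CC(C)(C)c1c(O)c(C=O)c(O[Si](C(C)C)(C(C)C)C(C)C)cc1O[Si](C(C)C)(C(C)C)C(C)C | intermediate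
16 | 4-hydroxybenzaldehyde | O=Cc1ccc(O)cc1 | starting material
17 | 4-(triisopropylsilyloxy)benzaldehyde | O=Cc1ccc(O[Si](C(C)C)(C(C)C)C(C)C)cc1 | intermediate
18 | [4-(2,2-dibromoethenyl)phenoxy]triisopropylsilane | BrC(Br)=Cc1ccc(O[Si](C(C)C)(C(C)C)C(C)C)cc1 | intermediate
19 | lithium [4-(triisopropylsilyloxy)phenyl]ethynide (not isolated) | [Li]C#Cc1ccc(O[Si](C(C)C)(C(C)C)C(C)C)cc1 | intermediate
20 | 2-{1-hydroxy-3-[4-(triisopropylsilyloxy)phenyl]prop-2-yn-1-yl}-6-(2-methylbut-3-en-2-yl)-3,5-bis(triisopropylsilyloxy)phenol (racemic) | C=CC(C)(C)c1c(O)c(C(O)C#Cc2ccc(O[Si](C(C)C)(C(C)C)C(C)C)cc2)c(O[Si](C(C)C)(C(C)C)C(C)C)cc1O[Si](C(C)C)(C(C)C)C(C)C | intermediate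
21 | 1-[2-hydroxy-3-(2-methylbut-3-en-2-yl)-4,6-bis(triisopropylsilyloxy)phenyl]-3-[4-(triisopropylsilyloxy)phenyl]prop-2-yn-1-one | C=CC(C)(C)c1c(O)c(C(=O)C#Cc2ccc(O[Si](C(C)C)(C(C)C)C(C)C)cc2)c(O[Si](C(C)C)(C(C)C)C(C)C)cc1O[Si](C(C)C)(C(C)C)C(C)C | intermediate
22 | (E)-3-(diethylamino)-1-[2-hydroxy-3-(2-methylbut-3-en-2-yl)-4,6-bis(triisopropylsilyloxy)phenyl]-3-[4-(triisopropylsilyloxy)phenyl]prop-2-en-1-one (not isolated) | CCN(CC)/C(c1ccc(O[Si](C(C)C)(C(C)C)C(C)C)cc1)=C/C(=O)c1c(O)c(C(C)(C)C=C)c(O[Si](C(C)C)(C(C)C)C(C)C)cc1O[Si](C(C)C)(C(C)C)C(C)C | intermediate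
23 | 8-(2-methylbut-3-en-2-yl)-5,7-bis(triisopropylsilyloxy)-2-[4-(triisopropylsilyloxy)phenyl]-4H-chromen-4-one | C=CC(C)(C)c1c(O[Si](C(C)C)(C(C)C)C(C)C)cc(O[Si](C(C)C)(C(C)C)C(C)C)c2c(=O)cc(-c3ccc(O[Si](C(C)C)(C(C)C)C(C)C)cc3)oc12 | intermediate
24 | {8-(2-methylbut-3-en-2-yl)-4-oxo-5,7-bis(triisopropylsilyloxy)-2-[4-(triisopropylsilyloxy)phenyl]-4H-chromen-3-yl}lithium (not isolated) | C=CC(C)(C)c1c(O[Si](C(C)C)(C(C)C)C(C)C)cc(O[Si](C(C)C)(C(C)C)C(C)C)c2c(=O)c([Li])c(-c3ccc(O[Si](C(C)C)(C(C)C)C(C)C)cc3)oc12 | intermediate
25 | dimethyl {8-(2-methylbut-3-en-2-yl)-4-oxo-5,7-bis(triisopropylsilyloxy)-2-[4-(triisopropylsilyloxy)phenyl]-4H-chromen-3-yl}boronate (not isolated) | C=CC(C)(C)c1c(O[Si](C(C)C)(C(C)C)C(C)C)cc(O[Si](C(C)C)(C(C)C)C(C)C)c2c(=O)c(B(OC)OC)c(-c3ccc(O[Si](C(C)C)(C(C)C)C(C)C)cc3)oc12 | intermediate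
26 | 3-hydroxy-8-(2-methylbut-3-en-2-yl)-5,7-bis(triisopropylsilyloxy)-2-[4-(triisopropylsilyloxy)phenyl]-4H-chromen-4-one | C=CC(C)(C)c1c(O[Si](C(C)C)(C(C)C)C(C)C)cc(O[Si](C(C)C)(C(C)C)C(C)C)c2c(=O)c(O)c(-c3ccc(O[Si](C(C)C)(C(C)C)C(C)C)cc3)oc12 | intermediate
27 | 3,5,7-trihydroxy-2-(4-hydroxyphenyl)-8-(2-methylbut-3-en-2-yl)-4H-chromen-4-one | C=CC(C)(C)c1c(O)cc(O)c2c(=O)c(O)c(-c3ccc(O)cc3)oc12 | target

## Step count and least certain steps

Total step count: 13. Longest linear sequence: 9 steps (steps 1, 2, 5, 6, 9, 10, 11, 12, 13 from 1; equally steps 3, 4, 5, 6, 9 to 13 from 5). The branch from 16 (steps 7 and 8) joins at step 9.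

**Step 5 (key step).** Two things may go wrong.
- The vinylogous-ester conjugation in 4 slows the first ring opening. The temperature needed may then be high enough for 9 to isomerise by a 1,3-silyl shift to a silylketene or to oligomerise.
- The quaternary carbon on the attacking alkyne carbon slows the [2+2] step. Dimerisation of vinylketene 10 and acylation of the product phenol by 10 may then take over.

The fallback gives up the cycloaddition and attaches the quaternary carbon by a sigmatropic shift. It sets out from 3 and comes back at 14.
- Commercial benzene-1,3,5-triol F1 is silylated with two equivalents of 3 (imidazole, DMF). 3,5-Bis(triisopropylsilyloxy)phenol F2 is separated from the mono- and tris-silyl ethers.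
- Mitsunobu etherification of F2 with 3-methylbut-2-en-1-ol (PPh3, diisopropyl azodicarboxylate, THF, 0 °C) gives 1-[(3-methylbut-2-en-1-yl)oxy]-3,5-bis(triisopropylsilyloxy)benzene F3.
- Aromatic Claisen rearrangement of F3 (N,N-diethylaniline, about 180 °C, or Eu(fod)3 in CHCl3) bonds the CMe2 terminus to an ortho carbon. The two ortho carbons are equivalent, and enolisation gives 14 with the free hydroxyl next to the quaternary group.
- The price is a statistical silylation and the known tendency of ortho-(1,1-dimethylallyl)phenols to rearrange further on long heating, so the rearrangement would be stopped early.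

**Step 4.** Addition of LiCHBr2 to the α-quaternary ester may be slow, the tertiary alkyl group may migrate incompletely in the carbenoid, or the ynolate may be silylated partly on carbon. The fallback builds the alkyne first and adds the oxygen last. It sets out from 6 and comes back at 8, which is silylated with 3 to 9 as in step 4.
- Reduction of 6 with i-Bu2AlH (CH2Cl2, −78 °C) gives 2,2-dimethylbut-3-enal F4.
- CBr4 and PPh3 give 1,1-dibromo-3,3-dimethylpenta-1,4-diene F5.
- Two equivalents of n-BuLi (THF, −78 °C) give (3,3-dimethylpent-4-en-1-yn-1-yl)lithium F6.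
- Oxidation of F6 with lithium tert-butyl peroxide (from tert-butyl hydroperoxide and LiN(SiMe3)2, −78 to 0 °C) gives ynolate 8.

**Step 9.** The lithium phenoxide turns the doubly ortho-substituted aldehyde into a vinylogous carboxylate, so addition may stall. The very electron-rich carbinol 20 may also ionise on work-up. The fallback replaces the aldehyde–acetylide union by a palladium-catalysed carbonylative annulation. It sets out from 14 and 18 and comes back at 23.
- Phenol 14 is iodinated at C4a with one equivalent of N-iodosuccinimide (CH2Cl2, −78 °C) to 2-iodo-6-(2-methylbut-3-en-2-yl)-3,5-bis(triisopropylsilyloxy)phenol F7. The ring is far more nucleophilic than the alkene, and C4a is less crowded than C6.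
- Dibromoalkene 18 is converted with two equivalents of n-BuLi and then water into 1-ethynyl-4-(triisopropylsilyloxy)benzene F8.
- F7, F8 and CO with PdCl2(PPh3)2 in Et2NH (60 to 100 °C) should give the aroyl complex of divalent palladium after oxidative addition to zerovalent palladium and CO insertion. Coupling with the alkyne gives ynone 21 in the flask, and the amine closes it through 22 to 23.

**Step 12.** Metalation at C3 may be incomplete in the crowded, silylated flavone, the amide base may attack elsewhere, or the boron-to-oxygen shift may be slow. The fallback uses electrophilic oxygen transfer instead of deprotonation. It sets out from 23 and comes back at 26.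
- Dimethyldioxirane (acetone, 0 °C, close to one equivalent) epoxidises the enol-ether-like C2–C3 double bond. The product is 2,3-epoxy-8-(2-methylbut-3-en-2-yl)-5,7-bis(triisopropylsilyloxy)-2-[4-(triisopropylsilyloxy)phenyl]chroman-4-one F9 (racemic; the ring fusion can only be cis).
- A trace of p-toluenesulfonic acid in CH2Cl2 at 0 °C opens F9 to 26.
- The risk of this detour is competing epoxidation of the terminal alkene. That is why it is not the first choice.

## Further compounds

F1 | step 5 | benzene-1,3,5-triol | Oc1cc(O)cc(O)c1
F2 | step 5 | 3,5-bis(triisopropylsilyloxy)phenol | Oc1cc(O[Si](C(C)C)(C(C)C)C(C)C)cc(O[Si](C(C)C)(C(C)C)C(C)C)c1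
F3 | step 5 | 1-[(3-methylbut-2-en-1-yl)oxy]-3,5-bis(triisopropylsilyloxy)benzene | CC(C)=CCOc1cc(O[Si](C(C)C)(C(C)C)C(C)C)cc(O[Si](C(C)C)(C(C)C)C(C)C)c1
F4 | step 4 | 2,2-dimethylbut-3-enal | C=CC(C)(C)C=O
F5 | step 4 | 1,1-dibromo-3,3-dimethylpenta-1,4-diene | C=CC(C)(C)C=C(Br)Br
F6 | step 4 | (3,3-dimethylpent-4-en-1-yn-1-yl)lithium | [Li]C#CC(C)(C)C=C
F7 | step 9 | 2-iodo-6-(2-methylbut-3-en-2-yl)-3,5-bis(triisopropylsilyloxy)phenol | C=CC(C)(C)c1c(O)c(I)c(O[Si](C(C)C)(C(C)C)C(C)C)cc1O[Si](C(C)C)(C(C)C)C(C)C
F8 | step 9 | 1-ethynyl-4-(triisopropylsilyloxy)benzene | C#Cc1ccc(O[Si](C(C)C)(C(C)C)C(C)C)cc1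
F9 | step 12 | 2,3-epoxy-8-(2-methylbut-3-en-2-yl)-5,7-bis(triisopropylsilyloxy)-2-[4-(triisopropylsilyloxy)phenyl]chroman-4-one (racemic, cis-fused) | C=CC(C)(C)c1c(O[Si](C(C)C)(C(C)C)C(C)C)cc(O[Si](C(C)C)(C(C)C)C(C)C)c2c1OC1(c3ccc(O[Si](C(C)C)(C(C)C)C(C)C)cc3)OC1C2=O
A1 | alternative 1 | (E)-1-[2,4,6-trihydroxy-3-(2-methylbut-3-en-2-yl)phenyl]-3-[4-(methoxymethoxy)phenyl]prop-2-en-1-one | C=CC(C)(C)c1c(O)cc(O)c(C(=O)/C=C/c2ccc(OCOC)cc2)c1O
A2 | alternative 1 | 4-hydroxy-6-{(E)-4-[4-(methoxymethoxy)phenyl]-2-oxobut-3-en-1-yl}-3-(2-methylbut-3-en-2-yl)-2H-pyran-2-one | C=CC(C)(C)c1c(O)cc(CC(=O)/C=C/c2ccc(OCOC)cc2)oc1=O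
A3 | alternative 2 | 3-hydroxy-5,7-bis(methoxymethoxy)-2-[4-(methoxymethoxy)phenyl]-8-(2-methylbut-3-en-2-yl)chroman-4-one (mixture of diastereomers) | C=CC(C)(C)c1c(OCOC)cc(OCOC)c2c1OC(c1ccc(OCOC)cc1)C(O)C2=O
A4 | alternative 2 | 2-{1-[4-(methoxymethoxy)phenyl]-2-oxoethoxy}-4,6-bis(methoxymethoxy)-3-(2-methylbut-3-en-2-yl)benzaldehyde (racemic) | C=CC(C)(C)c1c(OCOC)cc(OCOC)c(C=O)c1OC(C=O)c1ccc(OCOC)cc1
A5 | alternative 3 | 2-(allyloxy)-1-[6-hydroxy-2,4-bis(methoxymethoxy)-3-(2-methylbut-3-en-2-yl)phenyl]ethan-1-one | C=CC(C)(C)c1c(OCOC)cc(O)c(C(=O)COCC=C)c1OCOC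
A6 | alternative 3 | 3,5-bis(methoxymethoxy)-4-(2-methylbut-3-en-2-yl)-2-(trimethylsilyl)phenyl trifluoromethanesulfonate | C=CC(C)(C)c1c(OCOC)cc(OS(=O)(=O)C(F)(F)F)c([Si](C)(C)C)c1OCOC
A7 | alternative 3 | 2-(allyloxy)acetic acid | C=CCOCC(=O)O
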